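Target in percent is what is asked, but target in mM is what I compare between flasks.

| flask | starting material | solid reagent | remark | time |
|---|---|---|---|---|
| larch | 3.4 mM | 9.5 mM | run made earlier |  |
| cedar | 55 mM | 9.5 mM | run made earlier |  |
| north | 30 mM | 9.50 mM |  | 2.5 d |
| south | 3.0 mM | 9.50 mM |  | 2.5 d |
| east | 40 mM | 9.50 mM |  | 2.5 d |
| north-west | 5.0 mM | 9.50 mM |  | 2.5 d |
| south-west | 6.0 mM | 9.50 mM |  | 2.5 d |
| north-east | 10 mM | 9.50 mM |  | 2.5 d |

- larch (time / h: target / %, starting material / %): 5.00: 6, 98; 10.0: 8, 90; 15.0: 17, 81; 20.0: 23, 76; 25.0: 30, 65; 30.0: 34, 59
- cedar (time / h: target / %, starting material / %): 5.00: 2, 99; 10.0: 2, 97; 15.0: 3, 100; 20.0: 1, 96; 25.0: 5, 94; 30.0: 2, 95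

(readings scatter by 1.5 percentage points)

1. ranking by amount of target, in percent of the starting material charged, from high to low, at 2.5 d (north / south / east / north-west / south-west / north-east)
2. the amount of target, in percent of the starting material charged of the flask you put first, at 2.5 d
3. the amount of target, in percent of the starting material charged of the flask you put last, at 2.5 d

- solid, in amounts per volume of the solution: solid reagent
- the numbers in the tables scatter with a standard deviation of 1.5 percentage points
- at the start none of the solid reagent is in solution

My first guess is a rate proportional to [starting material]. Then the percent of target at equal times would match between the two runs. It doesn't: at 30.0 h larch shows 34 % and cedar 2 %. So I count in mM. Larch makes 0.0385 mM/h and cedar 0.0367 mM/h.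

The agreement looks too good: cedar's reading of 2 % carries a scatter of 1.5 percentage points. So I take cedar's highest reading instead, 5 % at 25.0 h. Even that gives 2.85 times the larch rate, while the charge is 16.2 times larger. So across these two runs the rate of target looks close to zero-order in starting material. I suspect that another concentration sets it: the dissolved solid reagent, which starts at none, with its dissolving as the rate-limiting step.

So I carry the budget, the mM of target that the larch rate gives over the asked time, reckoned as if the charge did not matter: 2.31 mM.

Does the rate slow as starting material falls? In larch, target at 30.0 h is twice that at 15.0 h, so these readings show no slowing, down to 2.01 mM of starting material. But the budget reckons south down to 0.688 mM, lower than that, so I trust its figure less. My reckoning gives south 77.1 % and east 5.78 %. In this reckoning south stands first and east last.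

The forecast gives the same order, south > north-west > south-west > north-east > north > east, but other numbers: 72 % (62 % to 82 %) and 7 % (5 % to 10 %). Its ground: “The reaction is therefore nearly zero-order in starting material, most likely limited by the solid reagent dissolving.”

The flasks give south > north-west > south-west > north-east > north > east, with 64.4 % first and 7.12 % last. The order holds, and the forecast's top stands 7.6 points too high.

    solid reagent ⇌ partner, rate k1*(cs1 - [partner]) while solid is left; crystals form when [partner] > cs1 (solubility = 4.70 mM, k = 4.40 × 10⁻⁴ /min)
    tight pair ⇌ loose pair (K = 1.70, k = 0.200 /min)
    partner + tight pair → target (k = 1700 /M/min)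
    starting material ⇌ tight pair (K = 4.50 × 10⁻⁴, k = 5.10 × 10⁻⁴ /min)
    2 partner → self-condensation product (k = 0.0160 /M/min)
    loose pair → side product (k = 1.20 × 10⁻⁴ /min)
    partner + loose pair → isomer of the product (k = 2800 /M/min)

East made 2.85 mM of target against my budget of 2.31 mM, and south made 1.93 mM. The neighbour is east's recipe with 24 mM of starting material. The budget over that charge gives 9.62 %. That flask gives 15.4 %, which is 3.70 mM of target, more than the budget. The neighbour flask keeps 70.0 % of its starting material, and 14.5 % stands as isomer of the product.

The earlier runs and the new flask stem from a simulated flask on assumed constants; noise was put on by code.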